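**Plan**
Retrosynthesis: the ring B NH2 goes back to an enol OH, the ring A O-acyl group back to a C-acyl group on the ring CH (retro-Claisen shift), and the ring A quaternary C-methyl back to C–H. This uncovers a C2-symmetric methylene-bis(acyl o-quinol) 13, and from it, by C-deacylation, 10.
Each ring of 10 is cut at the ring ketone–CH bond and at the other ring ketone–carbinol carbon bond, giving a lactic acid C2 unit and a β-methoxy-enoyl C4 unit; the two C4 units are joined through the bridging CH2 (methylene-bis-acetoacetate).
Enabling feature: both six-membered rings hold the same CH3–C(O)–C(=O) pair (carbinol carbon plus adjacent ring carbonyl carbon) next to a second ring ketone, with the same absolute configuration, so one lactate enolate can be acylated and then act as acyl acceptor on both halves.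
Forward: bis-acetoacetate → bis(β-methoxyenoyl chloride) 5; double annulation with dioxolanone 8 closes both rings at once (step 6); C-acylation; mono C-methylation with acyl shift differentiates ring A; ammonia completes ring B.
Stereochemistry: both carbinol centres come from (R)-lactic acid through the dioxolanone (self-regeneration of stereocentres); the ring A C–CH3 centre is set by methylation anti to the methyl on the neighbouring carbinol carbon; both sec-butyl centres come from (R)-2-methylbutanoic acid.

Key step: step 6

Remark: both 2-methylbutanoyl centres of the given structure are (R), so (R)-2-methylbutanoic acid (taken as purchasable) is used; the enol-ether geometry of 3, 4, 5 and 9 is drawn (E,E) and has no bearing, because step 6 passes through dienolates.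

Step 1
Reactants: 1 methyl acetoacetate (2 equiv)
Product: 2 dimethyl 2,4-diacetylpentanedioate (diastereomer mixture)
Conditions: 37% aq. CH2O (0.5 equiv), piperidine (cat.), MeOH, 0 °C to rt
Reagents that add atoms: formaldehyde, C=O
Why: Knoevenagel condensation of formaldehyde with one acetoacetate followed by Michael addition of the second should give the methylene-bis adduct, whose two enolizable CH centres are removed in step 2.

Step 2
Reactants: 2 dimethyl 2,4-diacetylpentanedioate
Product: 3 dimethyl (2E,2'E)-2,2'-methylenebis(3-methoxybut-2-enoate)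
Conditions: NaH (2.2 equiv), THF–DMPU, 0 °C; Me2SO4 (2.4 equiv), 0 °C to rt
Reagents that add atoms: dimethyl sulfate, COS(=O)(=O)OC
Why: The bis-sodium enolate (which cannot undergo intramolecular aldol closure because no free ketone remains) should be O-methylated by the hard electrophile in a dipolar aprotic medium (enolate O-alkylation), which fixes each methoxy group on the carbon it occupies in both rings of the target.

Step 3
Reactants: 3 dimethyl (2E,2'E)-2,2'-methylenebis(3-methoxybut-2-enoate)
Product: 4 (2E,2'E)-2,2'-methylenebis(3-methoxybut-2-enoic acid)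
Conditions: KOH, MeOH–H2O, 65 °C; then aq. HCl to pH 2
Reagents that add atoms: potassium hydroxide, [K+].[OH-]
Why: Ester saponification of the two vinylogous carbonate esters should proceed cleanly because β-methoxyacrylic acids are stable to base and do not decarboxylate.

Step 4
Reactants: 4 (2E,2'E)-2,2'-methylenebis(3-methoxybut-2-enoic acid)
Product: 5 (2E,2'E)-2,2'-methylenebis(3-methoxybut-2-enoyl chloride)
Conditions: (COCl)2, DMF (cat.), CH2Cl2, 0 °C to rt; evaporate and use crude
Reagents that add atoms: oxalyl chloride, O=C(Cl)C(=O)Cl
Why: Vilsmeier-catalysed acid chloride formation is routine for β-alkoxyacrylic acids and gives an acylating agent with no α-hydrogen.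

Step 5
Reactants: 6 (R)-lactic acid; 7 pivalaldehyde
Product: 8 (2R,5R)-2-tert-butyl-5-methyl-1,3-dioxolan-4-one (cis)
Conditions: TsOH·H2O (cat.), H2SO4 (cat.), pentane, reflux (Dean–Stark); cis isomer crystallized from pentane–Et2O at −78 °C
Reagents that add atoms: none
Why: Acid-catalysed acetalization of the hydroxy acid should give mainly the cis dioxolanone, in which the new acetal centre (set under thermodynamic control by the lactate centre and purified by crystallization) stores the configuration for step 6.

Step 6
Reactants: 8 (2R,5R)-2-tert-butyl-5-methyl-1,3-dioxolan-4-one (2.1 equiv); 5 (2E,2'E)-2,2'-methylenebis(3-methoxybut-2-enoyl chloride)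
Product: 10 2,2'-methylenebis[(6R)-5,6-dihydroxy-3-methoxy-6-methylcyclohexa-2,4-dien-1-one], via bis(acyldioxolanone) 9 (not isolated)
Conditions: LDA (2.1 equiv), THF, −78 °C; add 5, −78 °C; then LiHMDS (4.4 equiv), −78 to −20 °C; aq. HCl to pH 3
Reagents that add atoms: none
Why: Proposed new method: the lithium enolate of 8 should be C-acylated by each acid chloride of 5 on the face anti to the tert-butyl group to give 9, whose only acidic hydrogens are the γ-methyl hydrogens of the two β-methoxy enones; LiHMDS then forms the dienolates, whose γ-carbon adds to the acylal carbonyl of the neighbouring dioxolanone, and collapse of the tetrahedral intermediate expels the hemiacetal alkoxide, which loses pivalaldehyde and leaves the tertiary carbinol. The closest known reaction types are the C-acylation and alkylation of lactate-derived dioxolanone enolates and the vinylogous Dieckmann (Claisen) cyclization of γ-deprotonated β-alkoxy enones onto esters; new is their coupling, with the dioxolanone serving first as nucleophile and then as acyl donor. Each of the two carbocycles closes in a 6-(enolendo)-exo-trig Claisen condensation. The two new quaternary carbinol centres (the ring A C–O carbon and its ring B counterpart) are controlled by the (R)-acetal carbon, the acyl group taking the place of the lactate hydrogen with retention, so both should be R. The step needs C- over O-acylation and γ-deprotonation over attack of base on the lactone; the acid chloride at −78 °C, the absence of any α'-hydrogen in 9 and the six-membered transition state should secure this, and irreversible formation of the vinylogous-acid anion drives the closure.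

Step 7
Reactants: 10 2,2'-methylenebis[(6R)-5,6-dihydroxy-3-methoxy-6-methylcyclohexa-2,4-dien-1-one]; 11 (R)-2-methylbutanoic acid (2.2 equiv)
Product: 13 2,2'-methylenebis[(6R)-5,6-dihydroxy-3-methoxy-6-methyl-4-[(2R)-2-methylbutanoyl]cyclohexa-2,4-dien-1-one], via bis(enol ester) 12 (not isolated)
Conditions: DCC, DMAP, CH2Cl2, 0 °C to rt
Reagents that add atoms: none
Why: Steglich O-acylation of the two acidic ring enols followed by DMAP-mediated O-to-C acyl shift (the enol ester to 2-acyl-1,3-dione rearrangement) should place each acyl group on the ring CH between the enol carbon and the C–OMe carbon as a chelated β-triketone, while the hindered tertiary carbinols stay free and no stereocentre is formed.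

Step 8
Reactants: 13 2,2'-methylenebis[(6R)-5,6-dihydroxy-3-methoxy-6-methyl-4-[(2R)-2-methylbutanoyl]cyclohexa-2,4-dien-1-one]
Product: 15 hydroxy analogue of gilluone B (ring B enol OH in place of NH2), via C-methylated triketone 14 (not isolated)
Conditions: NaOMe (2.2 equiv), MeI (1.0 equiv), MeOH, 0 °C to rt; aq. NaH2PO4; unreacted 13 recycled
Reagents that add atoms: iodomethane, CI
Why: C-methylation of one acyl-dienolate at the ring carbon that carries the bridging CH2 and no acyl group (the classical gem-dialkylation of acylphloroglucinol anions; the two rings of 13 are homotopic) should enter anti to the methyl group on the neighbouring carbinol carbon and so set the quaternary C–CH3 centre cis to the carbinol oxygen, after which the methylated ring, no longer enolizable, passes its acyl group to the carbinol oxygen by methoxide-mediated retro-Claisen transfer (MeOH adds to the β-methoxy enone, the tertiary alkoxide attacks the acyl carbonyl, MeOH is lost again), while the other ring stays protected as its enolate.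

Step 9
Reactants: 15 hydroxy analogue of gilluone B
Product: 16 gilluone B
Conditions: NH4OAc, MeOH, 40 °C
Reagents that add atoms: ammonium acetate, CC(=O)[O-].[NH4+]
Why: Addition–elimination of ammonia at the ring enol carbon of the vinylogous acid (enaminone formation) should give the primary vinylogous amide, held by an N–H···O=C hydrogen bond to the acyl group, while the hindered ring A vinylogous ester and tertiary ester are left alone.

**Compound list**
1 | methyl acetoacetate | CC(=O)CC(=O)OC | starting material
2 | dimethyl 2,4-diacetylpentanedioate (diastereomer mixture) | COC(=O)C(CC(C(C)=O)C(=O)OC)C(C)=O | intermediate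
3 | dimethyl (2E,2'E)-2,2'-methylenebis(3-methoxybut-2-enoate) | COC(=O)/C(C/C(C(=O)OC)=C(/C)OC)=C(\C)OC | intermediate
4 | (2E,2'E)-2,2'-methylenebis(3-methoxybut-2-enoic acid) | OC(=O)/C(C/C(C(=O)O)=C(/C)OC)=C(\C)OC | intermediate
5 | (2E,2'E)-2,2'-methylenebis(3-methoxybut-2-enoyl chloride) | ClC(=O)/C(C/C(C(Cl)=O)=C(/C)OC)=C(\C)OC | intermediate
6 | (R)-lactic acid | C[C@@H](O)C(=O)O | starting material
7 | pivalaldehyde | CC(C)(C)C=O | starting material
8 | (2R,5R)-2-tert-butyl-5-methyl-1,3-dioxolan-4-one (cis) | C[C@H]1O[C@@H](C(C)(C)C)OC1=O | intermediate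
9 | (2E,4E)-1,5-bis[(2R,5S)-2-tert-butyl-5-methyl-4-oxo-1,3-dioxolan-5-yl]-2,4-bis(1-methoxyethylidene)pentane-1,5-dione | C[C@@]1(C(=O)/C(C/C(C(=O)[C@]2(C)O[C@@H](C(C)(C)C)OC2=O)=C(/C)OC)=C(\C)OC)O[C@@H](C(C)(C)C)OC1=O | intermediate
10 | 2,2'-methylenebis[(6R)-5,6-dihydroxy-3-methoxy-6-methylcyclohexa-2,4-dien-1-one] | O[C@]1(C)C(O)=CC(OC)=C(CC2=C(OC)C=C(O)[C@@](C)(O)C2=O)C1=O | intermediate
11 | (R)-2-methylbutanoic acid | CC[C@@H](C)C(=O)O | starting material
12 | 2,2'-methylenebis[(6R)-6-hydroxy-3-methoxy-6-methyl-5-{[(2R)-2-methylbutanoyl]oxy}cyclohexa-2,4-dien-1-one] | O[C@]1(C)C(OC(=O)[C@H](C)CC)=CC(OC)=C(CC2=C(OC)C=C(OC(=O)[C@H](C)CC)[C@@](C)(O)C2=O)C1=O | intermediate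
13 | 2,2'-methylenebis[(6R)-5,6-dihydroxy-3-methoxy-6-methyl-4-[(2R)-2-methylbutanoyl]cyclohexa-2,4-dien-1-one] | O[C@]1(C)C(O)=C(C(=O)[C@H](C)CC)C(OC)=C(CC2=C(OC)C(C(=O)[C@H](C)CC)=C(O)[C@@](C)(O)C2=O)C1=O | intermediate
14 | C-methylated triketone: ring A is 2-hydroxy-5-methoxy-2,6-dimethyl-4-[(2R)-2-methylbutanoyl]cyclohex-4-ene-1,3-dione (new 6-methyl cis to the 2-hydroxyl, carbinol centre as in 13), its C6 joined by CH2 to C2 of an unchanged (6R)-5,6-dihydroxy-3-methoxy-6-methyl-4-[(2R)-2-methylbutanoyl]cyclohexa-2,4-dien-1-one ring | O[C@]1(C)C(=O)C(C(=O)[C@H](C)CC)=C(OC)[C@@](C)(CC2=C(OC)C(C(=O)[C@H](C)CC)=C(O)[C@@](C)(O)C2=O)C1=O | intermediate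
15 | (1R,5R)-5-{[(5R)-4,5-dihydroxy-2-methoxy-5-methyl-3-[(2R)-2-methylbutanoyl]-6-oxocyclohexa-1,3-dien-1-yl]methyl}-4-methoxy-1,5-dimethyl-2,6-dioxocyclohex-3-en-1-yl (2R)-2-methylbutanoate | CC[C@@H](C)C(=O)O[C@]1(C)C(=O)C=C(OC)[C@@](C)(CC2=C(OC)C(C(=O)[C@H](C)CC)=C(O)[C@@](C)(O)C2=O)C1=O | intermediate
16 | gilluone B, (1R,5R)-5-{[(5R)-4-amino-5-hydroxy-2-methoxy-5-methyl-3-[(2R)-2-methylbutanoyl]-6-oxocyclohexa-1,3-dien-1-yl]methyl}-4-methoxy-1,5-dimethyl-2,6-dioxocyclohex-3-en-1-yl (2R)-2-methylbutanoate | CC[C@@H](C)C(=O)O[C@]1(C)C(=O)C=C(OC)[C@@](C)(CC2=C(OC)C(C(=O)[C@H](C)CC)=C(N)[C@@](C)(O)C2=O)C1=O | target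

Total step count: 9. Longest linear sequence: 8 (steps 1, 2, 3, 4, 6, 7, 8, 9; step 5 is a one-step side branch).

**Steps most likely to fail**

Step 6. The γ-dienolates may not close onto the acylal carbonyl: the amide base may attack the lactone, or liberated pivalaldehyde may undergo aldol addition, before the ring closes. The fallback sets out from 9, obtained by quenching step 6 after the acylation stage. Acid-catalysed methanolysis (HCl, MeOH) opens both dioxolanones with loss of pivalaldehyde to dimethyl (2S,8S,4E,6E)-2,8-dihydroxy-4,6-bis(1-methoxyethylidene)-2,8-dimethyl-3,7-dioxononanedioate F1. Silylation (TMSOTf, 2,6-lutidine) gives the bis(trimethylsilyl ether) F2, so that no alkoxide can trigger retro-Claisen cleavage. A conventional double vinylogous Dieckmann cyclization onto the methyl esters (LiHMDS, THF, −78 to 0 °C) and acidic work-up with desilylation returns to 10.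

Step 8. The second ring may be methylated about as fast as the first (loss of mono-selectivity), and enol O-methylation may compete. The fallback sets out from 13 and inverts the order of the last two operations. Condensation with one equivalent of ammonia (NH4OAc, MeOH) gives the mono-enaminone F3, whose aminated ring no longer forms an enolate. NaOMe/MeI in MeOH then methylates only the remaining triketone ring, with the same acyl shift, and the route is rejoined at 16.

Step 9. Ammonia may condense at the exocyclic acyl carbonyl or displace a ring methoxy group instead of reacting at the ring enol carbon. The fallback sets out from 15. Sulfonylation of the acidic ring enol (TsCl, Et3N, CH2Cl2) gives the vinylogous acyl tosylate F4. Addition–elimination with NaN3 in DMF gives the β-azido enone F5, and Staudinger reduction (PPh3, THF–H2O) delivers 16.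

**Further compounds**
F1 | step 6 | dimethyl (2S,8S,4E,6E)-2,8-dihydroxy-4,6-bis(1-methoxyethylidene)-2,8-dimethyl-3,7-dioxononanedioate | O[C@](C)(C(=O)OC)C(=O)/C(C/C(C(=O)[C@](C)(O)C(=O)OC)=C(/C)OC)=C(\C)OC
F2 | step 6 | bis(trimethylsilyl ether) of F1 | C[Si](C)(C)O[C@](C)(C(=O)OC)C(=O)/C(C/C(C(=O)[C@](C)(O[Si](C)(C)C)C(=O)OC)=C(/C)OC)=C(\C)OC
F3 | step 8 | mono-enaminone of 13 (one ring enol OH replaced by NH2) | O[C@]1(C)C(O)=C(C(=O)[C@H](C)CC)C(OC)=C(CC2=C(OC)C(C(=O)[C@H](C)CC)=C(N)[C@@](C)(O)C2=O)C1=O
F4 | step 9 | ring B enol 4-methylbenzenesulfonate of 15 | CC[C@@H](C)C(=O)O[C@]1(C)C(=O)C=C(OC)[C@@](C)(CC2=C(OC)C(C(=O)[C@H](C)CC)=C(OS(=O)(=O)c3ccc(C)cc3)[C@@](C)(O)C2=O)C1=O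
F5 | step 9 | ring B β-azido enone (N3 in place of the enol OH of 15) | CC[C@@H](C)C(=O)O[C@]1(C)C(=O)C=C(OC)[C@@](C)(CC2=C(OC)C(C(=O)[C@H](C)CC)=C(N=[N+]=[N-])[C@@](C)(O)C2=O)C1=O
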